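**Strategy.** Ring B (C5–C6–C7–C8–C9–C10, labdane numbering) is taken apart at C5–C10 and C8–C9, the two bonds that flank C9–C10. In an acyclic triene the enoate C9=C10 is the dienophile, C5=C6–C7=C8 the diene and C1–C4 the tether, so a single Lewis-acid-promoted intramolecular Diels–Alder reaction closes rings A and B and sets C5, C9 and C10. A C3 acetoxy group of the opposite configuration to the target is carried on purpose: equatorial in the tether, it fixes the absolute sense and is later inverted by oxidation and hindered-hydride reduction. The C6=C7 alkene left by the cycloaddition is then moved to C7=C8, and the side chain is added by B-alkyl Suzuki coupling.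

Key step: step 5

Remark on numbering: labdane numbers are used throughout (C3 carbinol, C4 gem-dimethyl, C5/C10 ring fusion, C9 side-chain carbon); bicyclic intermediates without C12–C16 are named as drimanes (C11 on C9, methyls on C4, C8, C10).

Assumption: the (R)-SEGPHOS iridium catalyst in step 2 gives the (6R)-carbinol; if the sense of induction is the opposite, the enantiomeric ligand is used.

Step 1
Reactants: 1 methyl (2E)-3,7-dimethylocta-2,6-dienoate (methyl geranate)
Product: 3 methyl (2E)-3-methyl-6-oxohex-2-enoate, via methyl 6,7-epoxygeranate 2 (not isolated)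
Conditions: mCPBA, CH2Cl2, 0 °C; then H5IO6, THF/H2O, 0 → 23 °C
Reagents that add atoms: mCPBA, O=C(OO)c1cccc(Cl)c1
Why: Prilezhaev epoxidation should take the electron-rich 6,7-alkene in preference to the conjugated 2,3-alkene, and periodic acid then hydrolyses and cleaves the trisubstituted epoxide to the aldehyde and acetone, leaving the E enoate untouched.

Step 2
Reactants: 3 methyl (2E)-3-methyl-6-oxohex-2-enoate; 4 3-methylbuta-1,2-diene
Product: 5 methyl (2E,6R)-6-hydroxy-3,7,7-trimethylnona-2,8-dienoate
Conditions: [Ir(cod)Cl]2 (2.5 mol %), (R)-SEGPHOS (5 mol %), 4-cyano-3-nitrobenzoic acid (10 mol %), Cs2CO3 (20 mol %), i-PrOH (2 equiv), toluene, 60 °C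
Reagents that add atoms: none
Why: Iridium-catalysed transfer-hydrogenative reverse prenylation: hydrometalation of the allene gives a dimethylallyl iridium species that adds through its substituted terminus in a closed chair transition state, the chiral bisphosphine choosing the aldehyde face and so setting C6 (labdane C3) as R.

Step 3
Reactants: 5 methyl (2E,6R)-6-hydroxy-3,7,7-trimethylnona-2,8-dienoate
Product: 6 methyl (2E,6R)-6-acetoxy-3,7,7-trimethylnona-2,8-dienoate
Conditions: Ac2O, DMAP, pyridine, CH2Cl2, 23 °C
Reagents that add atoms: acetic anhydride, CC(=O)OC(C)=O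
Why: DMAP-catalysed acylation of the hindered secondary alcohol should go to completion and masks the hydroxyl for the Lewis-acid step without touching the stereocentre.

Step 4
Reactants: 6 methyl (2E,6R)-6-acetoxy-3,7,7-trimethylnona-2,8-dienoate; 7 (1E)-1-bromoprop-1-ene
Product: 8 methyl (2E,6R,8E,10E)-6-acetoxy-3,7,7-trimethyldodeca-2,8,10-trienoate
Conditions: Pd(OAc)2 (5 mol %), P(o-tol)3 (10 mol %), K2CO3, Bu4NCl, DMF, 70 °C, sealed tube
Reagents that add atoms: none
Why: Heck alkenylation: the propenylpalladium species should add to the terminal carbon of the vinyl group, and because the neighbouring carbon is quaternary, β-hydride elimination can only give the conjugated E,E-diene with the bromide geometry retained.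

Step 5
Reactants: 8 methyl (2E,6R,8E,10E)-6-acetoxy-3,7,7-trimethyldodeca-2,8,10-trienoate
Product: 9 methyl (3R,5S,8R,9R,10R)-3-acetoxydrim-6-en-11-oate
Conditions: EtAlCl2 (2.5 equiv), CH2Cl2, −78 → 23 °C
Reagents that add atoms: none
Why: EtAlCl2 binds the enoate carbonyl and lowers its LUMO, so that the diene C5=C6–C7=C8 and the dienophile C9=C10 should combine in a concerted, asynchronous [4+2] cycloaddition that forms C5–C10 and C8–C9 in one operation. The closest known reaction type is the Lewis-acid-promoted type 1 intramolecular Diels–Alder reaction of (E,E,E)-deca-1,3,9-triene esters to trans-fused octalins. Ring B is closed by the cycloaddition itself and ring A by the four-carbon tether C1–C4, which folds as a six-membered chair while the C5–C10 bond forms. C5 follows from the E geometry of C5=C6, C9 and C10 (CO2Me cis to 10-CH3) from the E dienophile by suprafacial addition, and the trans ring fusion from the endo position of the complexed ester with the tether anti. The absolute sense is fixed by C3, whose Lewis-acid-complexed acetoxy group should stay equatorial in the chair tether, while C8 is only transient. The step needs endo over exo and one diene face: the first is secured by carbonyl complexation, the second by the equatorial acetoxy group, and the gem-dimethyl group should speed the closure.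

Step 6
Reactants: 9 methyl (3R,5S,8R,9R,10R)-3-acetoxydrim-6-en-11-oate
Product: 10 (3R,5S,8R,9R,10R)-drim-6-ene-3,11-diol
Conditions: LiAlH4, THF, 0 → 23 °C; then H2O, aq. NaOH
Reagents that add atoms: none
Why: Hydride reduction should take the methyl ester to the primary alcohol and cleave the acetate in one operation without touching any stereocentre or the alkene.

Step 7
Reactants: 10 (3R,5S,8R,9R,10R)-drim-6-ene-3,11-diol
Product: 11 (3R,5S,9R,10R)-drim-7-ene-3,11-diol
Conditions: RhCl3·3H2O (10 mol %), EtOH, 80 °C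
Reagents that add atoms: none
Why: Rhodium-hydride-catalysed positional alkene isomerisation (hydrometalation then β-hydride elimination): Rh–H should add from the face opposite the cis 8-CH3 and 10-CH3 groups with rhodium on C7 and eliminate the syn tertiary H-8, driven by the trisubstituted alkene and loss of the syn 8-CH3/10-CH3 strain, while a further shift would need a tertiary alkylrhodium.

Step 8
Reactants: 11 (3R,5S,9R,10R)-drim-7-ene-3,11-diol
Product: 12 (5S,9R,10R)-3-oxodrim-7-en-11-al
Conditions: Dess–Martin periodinane (3 equiv), NaHCO3, CH2Cl2, 0 → 23 °C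
Reagents that add atoms: none
Why: Dess–Martin oxidation should convert both alcohols under buffered conditions that do not enolise the β,γ-unsaturated aldehyde, and it erases the C3 stereocentre on purpose.

Step 9
Reactants: 12 (5S,9R,10R)-3-oxodrim-7-en-11-al
Product: 13 (5S,9R,10R)-11-methylidenedrim-7-en-3-one (9-vinyl ketone)
Conditions: Ph3PCH3Br, KN(SiMe3)2, THF, 0 °C; then 12, −78 → −20 °C
Reagents that add atoms: methyltriphenylphosphonium bromide, C[P+](c1ccccc1)(c1ccccc1)c1ccccc1.[Br-]
Why: Wittig methylenation: the unstabilised ylide should add to the aldehyde much faster than to the hindered α,α-dimethyl ketone, and the low temperature should keep the hindered H-9 from being removed.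

Step 10
Reactants: 13 (5S,9R,10R)-11-methylidenedrim-7-en-3-one
Product: 14 (3S,5S,9R,10R)-11-methylidenedrim-7-en-3-ol
Conditions: K[(s-Bu)3BH], THF, −78 °C; then H2O
Reagents that add atoms: none
Why: The bulky trialkylborohydride should attack the C3 ketone along the equatorial trajectory, away from the syn-axial H-1 and H-5, to give the axial (3S) alcohol, as is usual for 4,4-dimethyl-3-oxo terpenoids.

Step 11
Reactants: 15 ethyl 3-oxobutanoate
Product: 16 ethyl (2E)-3-{[(trifluoromethyl)sulfonyl]oxy}but-2-enoate
Conditions: Tf2O, aq. Me4NOH, hexanes, 5 °C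
Reagents that add atoms: trifluoromethanesulfonic anhydride, O=S(=O)(OS(=O)(=O)C(F)(F)F)C(F)(F)F
Why: O-Triflation of the β-keto ester enolate: the non-chelating tetramethylammonium counter-ion should favour the E enolate and hence the E enol triflate.

Step 12
Reactants: 14 (3S,5S,9R,10R)-11-methylidenedrim-7-en-3-ol; 16 ethyl (2E)-3-{[(trifluoromethyl)sulfonyl]oxy}but-2-enoate
Product: 18 ethyl (3S,5S,9R,10S,13E)-3-hydroxylabda-7,13-dien-15-oate, via B-alkyl-9-BBN adduct 17 (not isolated)
Conditions: 9-BBN (2.5 equiv), THF, 0 → 23 °C; then 16, Pd(dppf)Cl2 (5 mol %), aq. K3PO4, DMF, 23 °C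
Reagents that add atoms: none
Why: 9-BBN should hydroborate only the monosubstituted vinyl group at its terminus (excess covers the hindered hydroxyl), and B-alkyl Suzuki–Miyaura coupling with the enol triflate proceeds with retention, which fixes the 13E alkene.

Step 13
Reactants: 18 ethyl (3S,5S,9R,10S,13E)-3-hydroxylabda-7,13-dien-15-oate
Product: 19 (3S,5S,9R,10S,13E)-labda-7,13-diene-3,15-diol
Conditions: i-Bu2AlH (3.5 equiv), CH2Cl2, −78 °C; then aq. Rochelle salt
Reagents that add atoms: none
Why: The aluminium hydride should reduce the conjugated ester by 1,2-addition to the allylic alcohol without touching either alkene.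

Step 14
Reactants: 19 (3S,5S,9R,10S,13E)-labda-7,13-diene-3,15-diol; 20 (3S)-3-methylpentanoic acid
Product: 21 (3S,5S,9R,10S,13E)-3-hydroxylabda-7,13-dien-15-yl (3S)-3-methylpentanoate
Conditions: EDC·HCl, DMAP (cat.), CH2Cl2, 0 °C
Reagents that add atoms: none
Why: Steglich esterification should acylate only the primary allylic alcohol, since the axial 3-OH beside the gem-dimethyl group is too hindered to compete, and the acid stereocentre β to the carboxyl cannot epimerise.

**Compound list**

1 | methyl (2E)-3,7-dimethylocta-2,6-dienoate (methyl geranate) | COC(=O)/C=C(\C)CCC=C(C)C | starting material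
2 | methyl (2E)-5-(3,3-dimethyloxiran-2-yl)-3-methylpent-2-enoate (racemic) | COC(=O)/C=C(\C)CCC1OC1(C)C | intermediate
3 | methyl (2E)-3-methyl-6-oxohex-2-enoate | COC(=O)/C=C(\C)CCC=O | intermediate
4 | 3-methylbuta-1,2-diene | CC(C)=C=C | starting material
5 | methyl (2E,6R)-6-hydroxy-3,7,7-trimethylnona-2,8-dienoate | COC(=O)/C=C(\C)CC[C@@H](O)C(C)(C)C=C | intermediate
6 | methyl (2E,6R)-6-acetoxy-3,7,7-trimethylnona-2,8-dienoate | COC(=O)/C=C(\C)CC[C@@H](OC(C)=O)C(C)(C)C=C | intermediate
7 | (1E)-1-bromoprop-1-ene | C/C=C/Br | starting material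
8 | methyl (2E,6R,8E,10E)-6-acetoxy-3,7,7-trimethyldodeca-2,8,10-trienoate | COC(=O)/C=C(\C)CC[C@@H](OC(C)=O)C(C)(C)/C=C/C=C/C | intermediate
9 | methyl (3R,5S,8R,9R,10R)-3-acetoxydrim-6-en-11-oate (trans-fused; 3-OAc, 8-CH3, 9-CO2Me and 10-CH3 on one face) | COC(=O)[C@@H]1[C@H](C)C=C[C@@H]2C(C)(C)[C@H](OC(C)=O)CC[C@@]12C | intermediate
10 | (3R,5S,8R,9R,10R)-drim-6-ene-3,11-diol | OC[C@@H]1[C@H](C)C=C[C@@H]2C(C)(C)[C@H](O)CC[C@@]12C | intermediate
11 | (3R,5S,9R,10R)-drim-7-ene-3,11-diol | OC[C@@H]1C(C)=CC[C@@H]2C(C)(C)[C@H](O)CC[C@@]12C | intermediate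
12 | (5S,9R,10R)-3-oxodrim-7-en-11-al | O=C[C@@H]1C(C)=CC[C@@H]2C(C)(C)C(=O)CC[C@@]12C | intermediate
13 | (5S,9R,10R)-11-methylidenedrim-7-en-3-one (9-vinyl ketone) | C=C[C@@H]1C(C)=CC[C@@H]2C(C)(C)C(=O)CC[C@@]12C | intermediate
14 | (3S,5S,9R,10R)-11-methylidenedrim-7-en-3-ol (axial 3-OH, cis to H-5) | C=C[C@@H]1C(C)=CC[C@@H]2C(C)(C)[C@@H](O)CC[C@@]12C | intermediate
15 | ethyl 3-oxobutanoate | CCOC(=O)CC(C)=O | starting material
16 | ethyl (2E)-3-{[(trifluoromethyl)sulfonyl]oxy}but-2-enoate | CCOC(=O)/C=C(\C)OS(=O)(=O)C(F)(F)F | intermediate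
17 | 9-borabicyclo[3.3.1]nonane adduct of 14, boron on the terminal carbon of the former vinyl group | B1(CC[C@@H]3C(C)=CC[C@@H]4C(C)(C)[C@@H](O)CC[C@@]34C)C2CCCC1CCC2 | intermediate
18 | ethyl (3S,5S,9R,10S,13E)-3-hydroxylabda-7,13-dien-15-oate | CCOC(=O)/C=C(\C)CC[C@@H]1C(C)=CC[C@@H]2C(C)(C)[C@@H](O)CC[C@@]12C | intermediate
19 | (3S,5S,9R,10S,13E)-labda-7,13-diene-3,15-diol | OC/C=C(\C)CC[C@@H]1C(C)=CC[C@@H]2C(C)(C)[C@@H](O)CC[C@@]12C | intermediate
20 | (3S)-3-methylpentanoic acid | CC[C@H](C)CC(=O)O | starting material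
21 | (3S,5S,9R,10S,13E)-3-hydroxylabda-7,13-dien-15-yl (3S)-3-methylpentanoate | CC[C@H](C)CC(=O)OC/C=C(\C)CC[C@@H]1C(C)=CC[C@@H]2C(C)(C)[C@@H](O)CC[C@@]12C | target

**Count.** Total step count: 14. Longest linear sequence: 13 steps (steps 1–10 and 12–14, from methyl geranate); step 11 makes the coupling partner.

**Steps most likely to fail**

Step 5. The β,β-disubstituted enoate may add too slowly to the hindered diene terminus (C5, next to the quaternary C4). The endo and facial preferences may also erode under the syn 4-CH3/10-CH3 strain that builds up in the trans-fused transition state, giving cis-fused or C3-mismatched skeletons, and the Lewis acid may attack the acetate. The fallback sets out from 8 and comes back at 10; it swaps the ester for a far more reactive enal dienophile. i-Bu2AlH (4 equiv, CH2Cl2, −78 °C) reduces both esters of 8 to (2E,6R,8E,10E)-3,7,7-trimethyldodeca-2,8,10-triene-1,6-diol F1. MnO2 in CH2Cl2 oxidises only the allylic alcohol to (2E,6R,8E,10E)-6-hydroxy-3,7,7-trimethyldodeca-2,8,10-trienal F2. Me2AlCl (2.2 equiv, CH2Cl2, −78 → −20 °C) turns the hydroxyl into a bulky equatorial aluminium alkoxide and activates the enal, so that the cycloaddition should proceed at low temperature to (3R,5S,8R,9R,10R)-3-hydroxydrim-6-en-11-al F3. NaBH4 in MeOH at 0 °C then gives 10.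

Step 7. The chain walk may stall at the hindered disubstituted alkene, run toward C5 and erase that stereocentre, or run on to the tetrasubstituted C8=C9 position. The fallback sets out from 9 and comes back at 11; it replaces catalysis by a dehydrogenation and deconjugative reduction that are regiospecific by mechanism. K2CO3 in MeOH removes the acetate to give methyl (3R,5S,8R,9R,10R)-3-hydroxydrim-6-en-11-oate F4. LiN(i-Pr)2 (2.2 equiv, THF, −78 → 0 °C) and then PhSeCl give methyl (3R,5R,8R,10R)-3-hydroxy-9-(phenylselanyl)drim-6-en-11-oate F5, with selenium entering cis to H-8. H2O2 (CH2Cl2, pyridine, 0 °C) brings about selenoxide syn-elimination, which can only use H-8, to give methyl (3R,5S,10R)-3-hydroxydrima-6,8-dien-11-oate F6. SmI2 (THF, HMPA, t-BuOH, −78 °C) reduces the dienoate at its termini C6 and C9, and kinetic α-protonation from the face opposite 10-CH3 gives the deconjugated methyl (3R,5S,9R,10R)-3-hydroxydrim-7-en-11-oate F7. LiAlH4 in THF then gives 11.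

Step 4. The alkenyl Heck coupling may suffer from slow insertion at the neopentyl-type alkene, palladium-hydride scrambling of the diene geometry, or homocoupling of the volatile bromide. The fallback sets out from 6 and comes back at 8; it builds the diene in two stereodefined operations. Johnson–Lemieux cleavage (OsO4 cat., NaIO4, 2,6-lutidine, dioxane/H2O) of the vinyl group gives methyl (2E,6R)-6-acetoxy-3,7,7-trimethyl-8-oxooct-2-enoate F8. Takai olefination (CrCl2, CHI3, THF, 0 °C) gives methyl (2E,6R,8E)-6-acetoxy-9-iodo-3,7,7-trimethylnona-2,8-dienoate F9. Suzuki coupling with (E)-prop-1-enylboronic acid (Pd(PPh3)4, K3PO4, THF/H2O, 40 °C) then gives 8.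

Further compounds
F1 | step 5 | (2E,6R,8E,10E)-3,7,7-trimethyldodeca-2,8,10-triene-1,6-diol | OC/C=C(\C)CC[C@@H](O)C(C)(C)/C=C/C=C/C
F2 | step 5 | (2E,6R,8E,10E)-6-hydroxy-3,7,7-trimethyldodeca-2,8,10-trienal | O=C/C=C(\C)CC[C@@H](O)C(C)(C)/C=C/C=C/C
F3 | step 5 | (3R,5S,8R,9R,10R)-3-hydroxydrim-6-en-11-al | O=C[C@@H]1[C@H](C)C=C[C@@H]2C(C)(C)[C@H](O)CC[C@@]12C
F4 | step 7 | methyl (3R,5S,8R,9R,10R)-3-hydroxydrim-6-en-11-oate | COC(=O)[C@@H]1[C@H](C)C=C[C@@H]2C(C)(C)[C@H](O)CC[C@@]12C
F5 | step 7 | methyl (3R,5R,8R,10R)-3-hydroxy-9-(phenylselanyl)drim-6-en-11-oate | COC(=O)[C@]1([Se]c3ccccc3)[C@H](C)C=C[C@@H]2C(C)(C)[C@H](O)CC[C@@]12C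
F6 | step 7 | methyl (3R,5S,10R)-3-hydroxydrima-6,8-dien-11-oate | COC(=O)C1=C(C)C=C[C@@H]2C(C)(C)[C@H](O)CC[C@@]12C
F7 | step 7 | methyl (3R,5S,9R,10R)-3-hydroxydrim-7-en-11-oate | COC(=O)[C@@H]1C(C)=CC[C@@H]2C(C)(C)[C@H](O)CC[C@@]12C
F8 | step 4 | methyl (2E,6R)-6-acetoxy-3,7,7-trimethyl-8-oxooct-2-enoate | COC(=O)/C=C(\C)CC[C@@H](OC(C)=O)C(C)(C)C=O
F9 | step 4 | methyl (2E,6R,8E)-6-acetoxy-9-iodo-3,7,7-trimethylnona-2,8-dienoate | COC(=O)/C=C(\C)CC[C@@H](OC(C)=O)C(C)(C)/C=C/I
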